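**Plan**
1. The first cut is the depside ester bond between the carboxyl carbon on carbon 1 of ring A and the oxygen on carbon 4 of ring B, the second the O–CH3 bond at carbon 2 of ring B; both rings then trace back to one protected 2,4-dioxy-6-(2-oxoheptyl)benzoic acid.
2. In that acid the ketone is cut at the C(=O)–pentyl bond (Weinreb amide plus pentyl Grignard reagent), which leaves a homophthalate diester.
3. The homophthalate is cut at two bonds at once: carbon 1 of ring A to its carboxyl carbon and the neighbouring carbon 6 of ring A to its CH2 carbon. With the oxygen on carbon 2 of ring A flanking carbon 1, this is the pattern that an alkoxy-directed aryne insertion into the C–C bond of a malonate delivers (ring B repeats it at its carbons 1, 6 and 2).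
4. Forward: phloroglucinol, bis(benzyl ether), ortho-silyl aryl triflate, aryne/malonate insertion, side-chain ketone, dioxolane acid. Part of this acid is converted into the ring B phenol, the two are esterified at the 4-oxygen of ring B, the 2-hydroxyl of ring B is methylated, and ketals and benzyl groups are removed.
5. No ring is built (both benzene rings come from phloroglucinol) and the target has no stereocentre, so all control is regiochemical.

Key step: step 5

Assumption: 2-(2-oxoalkyl)benzoates cyclise readily to isocoumarins or naphthols under acid or base, so both ketones are carried as dioxolanes from step 8 to step 13; sp3 centres in unisolated intermediates are uncontrolled and vanish again.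

**Route**

Step 1
Reactants: 1 phloroglucinol; 2 benzyl bromide
Product: 3 3,5-bis(benzyloxy)phenol
Conditions: BnBr (2 equiv), K2CO3, DMF, 0 °C → rt
Reagents that add atoms: benzyl bromide (second equivalent), BrCc1ccccc1
Why: Williamson etherification of a symmetric triol raises no regiochemical question, and with two equivalents of halide the bis-ether should be the main component of the statistical mixture, separable by chromatography from mono-ether (which can be resubmitted) and tris-ether.

Step 2
Reactants: 3 3,5-bis(benzyloxy)phenol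
Product: 4 3,5-bis(benzyloxy)phenyl isopropylcarbamate
Conditions: i-PrNCO, Et3N (cat.), CH2Cl2, rt
Reagents that add atoms: isopropyl isocyanate, CC(C)N=C=O
Why: Base-catalysed addition of the phenol to the isocyanate (carbamoylation) should give the N–H carbamate, which serves as ortho-directing group and can later be removed under mild base.

Step 3
Reactants: 4 3,5-bis(benzyloxy)phenyl isopropylcarbamate
Product: 8 3,5-bis(benzyloxy)-2-(trimethylsilyl)phenyl isopropylcarbamate, via N-silyl carbamate 5 (not isolated), via ortho-lithiated N-silyl carbamate 6 (not isolated), via N-silyl C-silyl carbamate 7 (not isolated)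
Conditions: t-BuMe2SiOTf, TMEDA, Et2O, 0 °C → rt; n-BuLi, TMEDA, −78 °C; Me3SiCl, −78 °C → rt; aq. NaHSO4
Reagents that add atoms: chlorotrimethylsilane, C[Si](C)(C)Cl
Why: Directed ortho-metalation: N-silylation gives 5, whose carbamate directs n-BuLi/TMEDA to the position between the carbamate and a benzyloxy group (both such positions are equivalent by symmetry) to give 6, Me3SiCl traps it as 7, and the acidic work-up removes the N-silyl group.

Step 4
Reactants: 8 3,5-bis(benzyloxy)-2-(trimethylsilyl)phenyl isopropylcarbamate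
Product: 10 3,5-bis(benzyloxy)-2-(trimethylsilyl)phenyl trifluoromethanesulfonate, via 2-silylphenol 9 (not isolated)
Conditions: Et2NH, DBU, MeCN, 40 °C; then PhNTf2, rt
Reagents that add atoms: N-phenylbis(trifluoromethanesulfonimide), O=S(=O)(N(c1ccccc1)S(=O)(=O)C(F)(F)F)C(F)(F)F
Why: E1cB cleavage of the N–H carbamate by DBU should release phenoxide 9 while the carbamoyl fragment is scavenged by Et2NH as a urea, and O-triflation in the same flask with PhNTf2 is mild enough to leave the aryl–silicon bond intact.

Step 5
Reactants: 10 3,5-bis(benzyloxy)-2-(trimethylsilyl)phenyl trifluoromethanesulfonate; 11 dimethyl malonate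
Product: 14 methyl 2,4-bis(benzyloxy)-6-(2-methoxy-2-oxoethyl)benzoate, via 3,5-bis(benzyloxy)benzyne 12 (not isolated), via benzocyclobutenoxide 13 (not isolated)
Conditions: KF, 18-crown-6, dimethyl malonate (excess), THF, rt
Reagents that add atoms: none
Why: Fluoride attacks the trimethylsilyl group of 10 and triflate is expelled to give aryne 12; the malonate anion adds to the aryne carbon remote from the flanking benzyloxy group, the aryl anion closes onto one ester carbonyl to give benzocyclobutenoxide 13, and fragmentation of the strained ring gives the ester-stabilised benzylic anion, which is protonated by more malonate and so carries the chain. The closest known reaction type is the insertion of arynes from 2-silylaryl triflates into the C–C sigma bond of malonates and beta-keto esters (aryne acyl-alkylation). No ring remains in the product; the only ring closed is the transient four-membered ring of 13, formed 4-exo-trig and opened again in the same flask. Compound 14 has no stereocentre, and the two sp3 centres of 13 are transient and uncontrolled. The step needs regioselective addition so that the carboxyl carbon ends up between the benzyloxy oxygen and the new CH2 group: the inductively withdrawing oxygen beside the triple bond distorts the aryne, directs the nucleophile to the distal carbon and stabilises the aryl anion next to it, and since the silyl and triflate groups of 10 fix the triple bond between their two carbons only one aryne can form. Excess malonate is meant to suppress a second arylation at the acidic methylene of the product.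

Step 6
Reactants: 14 methyl 2,4-bis(benzyloxy)-6-(2-methoxy-2-oxoethyl)benzoate
Product: 15 methyl 2,4-bis(benzyloxy)-6-{2-[methoxy(methyl)amino]-2-oxoethyl}benzoate
Conditions: MeNHOMe·HCl, i-PrMgCl, THF, −20 → 0 °C
Reagents that add atoms: N,O-dimethylhydroxylamine hydrochloride, CNOC.Cl
Why: Weinreb amide formation by aminolysis with the magnesium amide ClMgN(OMe)Me made in the flask should touch only the unhindered aliphatic ester, the aryl ester being shielded by its two ortho substituents.

Step 7
Reactants: 15 methyl 2,4-bis(benzyloxy)-6-{2-[methoxy(methyl)amino]-2-oxoethyl}benzoate; 16 pentylmagnesium bromide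
Product: 18 methyl 2,4-bis(benzyloxy)-6-(2-oxoheptyl)benzoate, via magnesium hemiaminal chelate 17 (not isolated)
Conditions: n-C5H11MgBr, THF, −78 → 0 °C; aq. NH4Cl
Reagents that add atoms: none
Why: Weinreb ketone synthesis: chelate 17 should persist until work-up, so only one pentyl group adds, and the hindered aryl ester is not attacked at low temperature.

Step 8
Reactants: 18 methyl 2,4-bis(benzyloxy)-6-(2-oxoheptyl)benzoate
Product: 19 methyl 2,4-bis(benzyloxy)-6-[(2-pentyl-1,3-dioxolan-2-yl)methyl]benzoate
Conditions: Me3SiOCH2CH2OSiMe3, Me3SiOTf (cat.), CH2Cl2, −78 → −20 °C; pyridine quench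
Reagents that add atoms: 1,2-bis(trimethylsilyloxy)ethane, C[Si](C)(C)OCCO[Si](C)(C)C
Why: Noyori ketalisation is aprotic and runs at low temperature, so the ketone should be masked without the acid-catalysed enol-lactonisation to an isocoumarin that a hot protic ketalisation would invite.

Step 9
Reactants: 19 methyl 2,4-bis(benzyloxy)-6-[(2-pentyl-1,3-dioxolan-2-yl)methyl]benzoate
Product: 20 2,4-bis(benzyloxy)-6-[(2-pentyl-1,3-dioxolan-2-yl)methyl]benzoic acid
Conditions: KOH, DMSO/H2O, 90 °C; then cold aq. KHSO4 to pH 4
Reagents that add atoms: potassium hydroxide (KOH), [K+].[OH-]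
Why: Saponification of a di-ortho-substituted methyl benzoate needs hydroxide in hot aqueous DMSO, conditions to which benzyl ethers and the dioxolane are inert and under which the masked ketone cannot condense onto the ester, while the cold buffered acidification is meant to spare the ketal.

Step 10
Reactants: 20 2,4-bis(benzyloxy)-6-[(2-pentyl-1,3-dioxolan-2-yl)methyl]benzoic acid; 2 benzyl bromide
Product: 22 benzyl 2,4-dihydroxy-6-[(2-pentyl-1,3-dioxolan-2-yl)methyl]benzoate, via dihydroxy acid 21 (not isolated)
Conditions: H2 (1 atm), Pd/C, EtOAc, rt; filter, evaporate; KHCO3, BnBr (1 equiv), DMF, rt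
Reagents that add atoms: none
Why: Hydrogenolysis of both benzyl ethers followed by carboxylate-selective SN2 benzylation (KHCO3 is too weak a base to ionise the phenols) should turn part of acid 20 into the ring B unit with its carboxyl held as a hydrogenolysable benzyl ester, the sensitive acid 21 being used without isolation.

Step 11
Reactants: 20 2,4-bis(benzyloxy)-6-[(2-pentyl-1,3-dioxolan-2-yl)methyl]benzoic acid; 22 benzyl 2,4-dihydroxy-6-[(2-pentyl-1,3-dioxolan-2-yl)methyl]benzoate
Product: 23 benzyl 4-({2,4-bis(benzyloxy)-6-[(2-pentyl-1,3-dioxolan-2-yl)methyl]benzoyl}oxy)-2-hydroxy-6-[(2-pentyl-1,3-dioxolan-2-yl)methyl]benzoate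
Conditions: EDC·HCl, DMAP, CH2Cl2, 0 °C → rt
Reagents that add atoms: none
Why: Steglich-type carbodiimide esterification should acylate only the 4-hydroxyl of 22, because the 2-hydroxyl is hydrogen-bonded to the ortho ester carbonyl and sterically flanked, the usual basis of regioselective depside formation.

Step 12
Reactants: 23 benzyl 4-({2,4-bis(benzyloxy)-6-[(2-pentyl-1,3-dioxolan-2-yl)methyl]benzoyl}oxy)-2-hydroxy-6-[(2-pentyl-1,3-dioxolan-2-yl)methyl]benzoate
Product: 24 benzyl 4-({2,4-bis(benzyloxy)-6-[(2-pentyl-1,3-dioxolan-2-yl)methyl]benzoyl}oxy)-2-methoxy-6-[(2-pentyl-1,3-dioxolan-2-yl)methyl]benzoate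
Conditions: MeI, K2CO3, DMF, 40 °C
Reagents that add atoms: iodomethane, CI
Why: Williamson O-methylation of the one remaining (chelated) phenol should be tolerated by the depside ester, which is flanked by two ortho substituents on an electron-rich ring, and by the benzyl ester under anhydrous K2CO3, and no enolisable ketone is exposed at this stage.

Step 13
Reactants: 24 benzyl 4-({2,4-bis(benzyloxy)-6-[(2-pentyl-1,3-dioxolan-2-yl)methyl]benzoyl}oxy)-2-methoxy-6-[(2-pentyl-1,3-dioxolan-2-yl)methyl]benzoate
Product: 25 benzyl 4-{[2,4-bis(benzyloxy)-6-(2-oxoheptyl)benzoyl]oxy}-2-methoxy-6-(2-oxoheptyl)benzoate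
Conditions: aq. HCl (1 M), THF, rt
Reagents that add atoms: water, O
Why: Acid-catalysed ketal hydrolysis under dilute aqueous conditions at room temperature should free both dialkyl ketones at a stage where no free carboxylic acid or phenol is present, which disfavours lactonisation of the 2-oxoalkyl benzoates.

Step 14
Reactants: 25 benzyl 4-{[2,4-bis(benzyloxy)-6-(2-oxoheptyl)benzoyl]oxy}-2-methoxy-6-(2-oxoheptyl)benzoate
Product: 26 arthonioic acid, 4-{[2,4-dihydroxy-6-(2-oxoheptyl)benzoyl]oxy}-2-methoxy-6-(2-oxoheptyl)benzoic acid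
Conditions: H2 (1 atm), Pd/C, EtOAc, rt
Reagents that add atoms: none
Why: Hydrogenolysis over Pd/C should remove the two benzyl ethers of ring A and the benzyl ester of ring B under neutral conditions that leave the depside ester, the aryl methyl ether and the non-benzylic ketones untouched.

**Compound list**
1 | phloroglucinol (benzene-1,3,5-triol) | Oc1cc(O)cc(O)c1 | starting material
2 | benzyl bromide | BrCc1ccccc1 | starting material
3 | 3,5-bis(benzyloxy)phenol | Oc1cc(OCc2ccccc2)cc(OCc2ccccc2)c1 | intermediate
4 | 3,5-bis(benzyloxy)phenyl isopropylcarbamate | CC(C)NC(=O)Oc1cc(OCc2ccccc2)cc(OCc2ccccc2)c1 | intermediate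
5 | 3,5-bis(benzyloxy)phenyl N-(tert-butyldimethylsilyl)-N-isopropylcarbamate | CC(C)N(C(=O)Oc1cc(OCc2ccccc2)cc(OCc2ccccc2)c1)[Si](C)(C)C(C)(C)C | intermediate
6 | [2,4-bis(benzyloxy)-6-{[N-(tert-butyldimethylsilyl)-N-isopropylcarbamoyl]oxy}phenyl]lithium | CC(C)N(C(=O)Oc1cc(OCc2ccccc2)cc(OCc2ccccc2)c1[Li])[Si](C)(C)C(C)(C)C | intermediate
7 | 3,5-bis(benzyloxy)-2-(trimethylsilyl)phenyl N-(tert-butyldimethylsilyl)-N-isopropylcarbamate | CC(C)N(C(=O)Oc1cc(OCc2ccccc2)cc(OCc2ccccc2)c1[Si](C)(C)C)[Si](C)(C)C(C)(C)C | intermediate
8 | 3,5-bis(benzyloxy)-2-(trimethylsilyl)phenyl isopropylcarbamate | CC(C)NC(=O)Oc1cc(OCc2ccccc2)cc(OCc2ccccc2)c1[Si](C)(C)C | intermediate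
9 | 3,5-bis(benzyloxy)-2-(trimethylsilyl)phenol (present as its DBU salt) | Oc1cc(OCc2ccccc2)cc(OCc2ccccc2)c1[Si](C)(C)C | intermediate
10 | 3,5-bis(benzyloxy)-2-(trimethylsilyl)phenyl trifluoromethanesulfonate | C[Si](C)(C)c1c(OS(=O)(=O)C(F)(F)F)cc(OCc2ccccc2)cc1OCc1ccccc1 | intermediate
11 | dimethyl malonate | COC(=O)CC(=O)OC | starting material
12 | 3,5-bis(benzyloxy)benzyne (1,2-didehydro-3,5-bis(benzyloxy)benzene) | C1#CC(OCc2ccccc2)=CC(OCc2ccccc2)=C1 | intermediate
13 | potassium 2,4-bis(benzyloxy)-8-methoxy-7-(methoxycarbonyl)bicyclo[4.2.0]octa-1,3,5-trien-8-olate (mixture of diastereomers) | COC(=O)C1c2cc(OCc3ccccc3)cc(OCc3ccccc3)c2C1([O-])OC.[K+] | intermediate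
14 | methyl 2,4-bis(benzyloxy)-6-(2-methoxy-2-oxoethyl)benzoate | COC(=O)Cc1cc(OCc2ccccc2)cc(OCc2ccccc2)c1C(=O)OC | intermediate
15 | methyl 2,4-bis(benzyloxy)-6-{2-[methoxy(methyl)amino]-2-oxoethyl}benzoate | CON(C)C(=O)Cc1cc(OCc2ccccc2)cc(OCc2ccccc2)c1C(=O)OC | intermediate
16 | pentylmagnesium bromide | CCCCC[Mg]Br | starting material
17 | bromomagnesium alkoxide of the tetrahedral adduct of 15 and the pentyl Grignard reagent (racemic) | CCCCCC(O[Mg]Br)(Cc1cc(OCc2ccccc2)cc(OCc2ccccc2)c1C(=O)OC)N(C)OC | intermediate
18 | methyl 2,4-bis(benzyloxy)-6-(2-oxoheptyl)benzoate | CCCCCC(=O)Cc1cc(OCc2ccccc2)cc(OCc2ccccc2)c1C(=O)OC | intermediate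
19 | methyl 2,4-bis(benzyloxy)-6-[(2-pentyl-1,3-dioxolan-2-yl)methyl]benzoate | CCCCCC1(Cc2cc(OCc3ccccc3)cc(OCc3ccccc3)c2C(=O)OC)OCCO1 | intermediate
20 | 2,4-bis(benzyloxy)-6-[(2-pentyl-1,3-dioxolan-2-yl)methyl]benzoic acid | CCCCCC1(Cc2cc(OCc3ccccc3)cc(OCc3ccccc3)c2C(=O)O)OCCO1 | intermediate
21 | 2,4-dihydroxy-6-[(2-pentyl-1,3-dioxolan-2-yl)methyl]benzoic acid | CCCCCC1(Cc2cc(O)cc(O)c2C(=O)O)OCCO1 | intermediate
22 | benzyl 2,4-dihydroxy-6-[(2-pentyl-1,3-dioxolan-2-yl)methyl]benzoate | CCCCCC1(Cc2cc(O)cc(O)c2C(=O)OCc2ccccc2)OCCO1 | intermediate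
23 | benzyl 4-({2,4-bis(benzyloxy)-6-[(2-pentyl-1,3-dioxolan-2-yl)methyl]benzoyl}oxy)-2-hydroxy-6-[(2-pentyl-1,3-dioxolan-2-yl)methyl]benzoate | CCCCCC1(Cc2cc(OCc3ccccc3)cc(OCc3ccccc3)c2C(=O)Oc2cc(O)c(C(=O)OCc3ccccc3)c(CC3(CCCCC)OCCO3)c2)OCCO1 | intermediate
24 | benzyl 4-({2,4-bis(benzyloxy)-6-[(2-pentyl-1,3-dioxolan-2-yl)methyl]benzoyl}oxy)-2-methoxy-6-[(2-pentyl-1,3-dioxolan-2-yl)methyl]benzoate | CCCCCC1(Cc2cc(OCc3ccccc3)cc(OCc3ccccc3)c2C(=O)Oc2cc(OC)c(C(=O)OCc3ccccc3)c(CC3(CCCCC)OCCO3)c2)OCCO1 | intermediate
25 | benzyl 4-{[2,4-bis(benzyloxy)-6-(2-oxoheptyl)benzoyl]oxy}-2-methoxy-6-(2-oxoheptyl)benzoate | CCCCCC(=O)Cc1cc(OCc2ccccc2)cc(OCc2ccccc2)c1C(=O)Oc1cc(OC)c(C(=O)OCc2ccccc2)c(CC(=O)CCCCC)c1 | intermediate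
26 | arthonioic acid, 4-{[2,4-dihydroxy-6-(2-oxoheptyl)benzoyl]oxy}-2-methoxy-6-(2-oxoheptyl)benzoic acid | CCCCCC(=O)Cc1cc(O)cc(O)c1C(=O)Oc1cc(CC(=O)CCCCC)c(C(=O)O)c(OC)c1 | target

**Count**
Total: 14 steps. Longest linear sequence: 14 steps (1 to 26; acid 20 is used twice, once as the ring A acid and once, through step 10, as the source of ring B).

**Steps most likely to fail**

Step 5. The aryl anion formed after addition of the malonate may be protonated before it closes onto the ester carbonyl, which would give plain alpha-arylation instead of insertion. The nucleophile may also add with the wrong orientation, or the acidic product may be arylated again. The fallback gives up the aryne and makes only the side-chain C–C bond by lateral lithiation. It sets out from benzyl bromide 2 and purchased methyl 2,4-dihydroxy-6-methylbenzoate F1. F1 would be dibenzylated (BnBr, K2CO3, DMF) to methyl 2,4-bis(benzyloxy)-6-methylbenzoate F2. The 6-methyl group of F2 would be deprotonated with LiN(i-Pr)2 (over two equivalents, THF, −78 °C) and C-acylated with dimethyl carbonate, which rejoins the route at 14.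

Step 12. Alkylation of the hydrogen-bonded phenoxide may be slow enough that acyl transfer or cleavage of the depside ester by phenoxide or adventitious hydroxide competes. The fallback methylates before the ester bond is made and sets out from 22. Selective allylation of the free 4-hydroxyl (allyl bromide, K2CO3, acetone, rt) would give benzyl 4-(allyloxy)-2-hydroxy-6-[(2-pentyl-1,3-dioxolan-2-yl)methyl]benzoate F3. Methylation (MeI, K2CO3, DMF) would give benzyl 4-(allyloxy)-2-methoxy-6-[(2-pentyl-1,3-dioxolan-2-yl)methyl]benzoate F4. Deallylation with catalytic Pd(PPh3)4 (a zerovalent palladium complex) and morpholine in THF would give benzyl 4-hydroxy-2-methoxy-6-[(2-pentyl-1,3-dioxolan-2-yl)methyl]benzoate F5. Esterification of F5 with acid 20 under the conditions of step 11 rejoins the route at 24.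

Step 13. On opening of a dioxolane, the neighbouring ester carbonyl may capture the oxocarbenium ion, leading to lactonisation towards an isocoumarin with loss of the ring B phenol (cleavage of the depside) or of benzyl alcohol. The fallback reverses the order of the last two operations and sets out from 24. Hydrogenolysis (H2, Pd/C, EtOAc) would first give 4-({2,4-dihydroxy-6-[(2-pentyl-1,3-dioxolan-2-yl)methyl]benzoyl}oxy)-2-methoxy-6-[(2-pentyl-1,3-dioxolan-2-yl)methyl]benzoic acid F6. In F6 the ring A ester carbonyl is tied up in a hydrogen bond to the free 2-hydroxyl of ring A and should be a poorer internal nucleophile, and capture by the free ring B carboxyl is reversible and harmless. The ketals of F6 would then be hydrolysed in aqueous THF with catalytic pyridinium p-toluenesulfonate, which rejoins the route at 26.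

**Further compounds**
F1 | step 5 | methyl 2,4-dihydroxy-6-methylbenzoate (methyl orsellinate, purchased) | COC(=O)c1c(C)cc(O)cc1O
F2 | step 5 | methyl 2,4-bis(benzyloxy)-6-methylbenzoate | COC(=O)c1c(C)cc(OCc2ccccc2)cc1OCc1ccccc1
F3 | step 12 | benzyl 4-(allyloxy)-2-hydroxy-6-[(2-pentyl-1,3-dioxolan-2-yl)methyl]benzoate | CCCCCC1(Cc2cc(OCC=C)cc(O)c2C(=O)OCc2ccccc2)OCCO1
F4 | step 12 | benzyl 4-(allyloxy)-2-methoxy-6-[(2-pentyl-1,3-dioxolan-2-yl)methyl]benzoate | CCCCCC1(Cc2cc(OCC=C)cc(OC)c2C(=O)OCc2ccccc2)OCCO1
F5 | step 12 | benzyl 4-hydroxy-2-methoxy-6-[(2-pentyl-1,3-dioxolan-2-yl)methyl]benzoate | CCCCCC1(Cc2cc(O)cc(OC)c2C(=O)OCc2ccccc2)OCCO1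
F6 | step 13 | 4-({2,4-dihydroxy-6-[(2-pentyl-1,3-dioxolan-2-yl)methyl]benzoyl}oxy)-2-methoxy-6-[(2-pentyl-1,3-dioxolan-2-yl)methyl]benzoic acid | CCCCCC1(Cc2cc(O)cc(O)c2C(=O)Oc2cc(OC)c(C(=O)O)c(CC3(CCCCC)OCCO3)c2)OCCO1
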